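Ring A is a cyclohexa-2,4-dienone whose C5 carries both allyl and methoxy (benzofuran numbering), so it can be cut into three two-carbon pieces without any aromatic intermediate: C5–C6 is the C=C bond of allyl(methoxy)ketene, while C7=C7a and C3a=C4 are two alkynes already linked by O1–C2–C3 of ring B. One nickel-templated [2+2+2] cycloaddition then forms C3a–C7a, C6–C7 and C4–C5, closes rings A and B and creates C5. Its precursor is an open-chain 1,6-diyne, the ethynyl ether of an anti homopropargylic alcohol carrying C2 and C3, reached in three steps; the ketene is prepared separately as a cold, salt-free solution.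

Key step: step 7

Assumption: atom labels (O1, C2, C3, C3a, C4 to C7, C7a) follow the benzofuran numbering of the target throughout; the stereodescriptors were checked against the target SMILES ((1S,2S) in the open chain maps onto trans-(2S,3S) in ring B; C5 is S, with the allyl group on the face of the C3 methyl group) and no structure needed correction; the sense of induction of DIOP at C5 cannot be predicted, so the ligand is taken as the enantiomer that proves to give 5S.

Step 1
Reactants: 1 (R)-but-3-yn-2-ol
Product: 2 (R)-but-3-yn-2-yl methanesulfonate
Conditions: MsCl (1.2 equiv), Et3N (1.5 equiv), CH2Cl2, −78 → 0 °C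
Reagents that add atoms: methanesulfonyl chloride, CS(=O)(=O)Cl
Why: O-Sulfonylation of the secondary alcohol (mesylation) leaves the C–O bond and therefore the R configuration untouched.

Step 2
Reactants: 2 (R)-but-3-yn-2-yl methanesulfonate; 3 3,4,5-trimethoxybenzaldehyde
Product: 5 (1S,2S)-2-methyl-1-(3,4,5-trimethoxyphenyl)but-3-yn-1-ol, via allenylzinc reagent 4 (not isolated)
Conditions: Pd(OAc)2 (5 mol %), PPh3 (5 mol %), Et2Zn (3 equiv), THF, −78 → −20 °C; aq. NH4Cl
Reagents that add atoms: none
Why: Zerovalent palladium displaces the mesylate in an anti SN2' sense and Et2Zn transmetallates to allenylzinc 4, which adds to the aldehyde through a closed six-membered SE2' transition state in which the aryl group avoids the allenyl methyl group (Marshall propargylation), so the R centre of 2 is passed on with net inversion to C3 (S) and the anti relationship sets C2 (S).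

Step 3
Reactants: 5 (1S,2S)-2-methyl-1-(3,4,5-trimethoxyphenyl)but-3-yn-1-ol; 6 trichloroethylene
Product: 10 5-[(1S,2S)-1-(ethynyloxy)-2-methylbut-3-yn-1-yl]-1,2,3-trimethoxybenzene, via potassium alkoxide 7 (not isolated), via dichlorovinyl ether 8 (not isolated), via dilithiated diyne 9 (not isolated)
Conditions: KH (1.05 equiv), THF, 0 °C; 6 (1.05 equiv), −50 °C → rt; n-BuLi (3.3 equiv), −78 → −40 °C; MeOH, −78 °C; chromatography on basic Al2O3
Reagents that add atoms: none
Why: The potassium alkoxide adds to dichloroacetylene generated in the flask from 6, and n-BuLi then brings about elimination and chlorine–lithium exchange to the lithium alkynyl ether (Greene ynol ether synthesis, one-pot variant), the third equivalent of base only masking the carbon alkyne as its acetylide, so that neither stereocentre is touched.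

Step 4
Reactants: 11 methoxyacetic acid; 12 allyl bromide
Product: 14 racemic 2-methoxypent-4-enoic acid, via dilithium enediolate 13 (not isolated)
Conditions: LiN(i-Pr)2 (2.2 equiv), THF, −78 → 0 °C; 12, −78 °C → rt; aq. HCl
Reagents that add atoms: none
Why: The enediolate of the α-alkoxy acid is C-alkylated by the reactive allylic bromide without the self-condensation open to the corresponding ester enolate (carboxylic acid dianion alkylation), and the racemic centre is of no concern because it becomes the sp2 carbon of the ketene.

Step 5
Reactants: 14 racemic 2-methoxypent-4-enoic acid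
Product: 15 racemic 2-methoxypent-4-enoyl chloride
Conditions: (COCl)2 (1.3 equiv), DMF (cat.), CH2Cl2, 0 °C → rt; short-path distillation
Reagents that add atoms: oxalyl chloride, O=C(Cl)C(=O)Cl
Why: Acid chloride formation through the Vilsmeier intermediate gives only gaseous by-products and a chloride clean enough for the dehydrochlorination that follows.

Step 6
Reactants: 15 racemic 2-methoxypent-4-enoyl chloride
Product: 16 allyl(methoxy)ketene (2-methoxypenta-1,4-dien-1-one) as a cold toluene solution
Conditions: Et3N (1.05 equiv), toluene, −20 → 0 °C; filtration under argon at −20 °C; used at once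
Reagents that add atoms: none
Why: The α-methoxy group acidifies the α-hydrogen enough for Et3N to dehydrochlorinate the acid chloride at low temperature (ketene formation by dehydrohalogenation), and cold filtration removes the ammonium salt so that neither acid chloride nor chloride reaches the nickel catalyst.

Step 7
Reactants: 10 5-[(1S,2S)-1-(ethynyloxy)-2-methylbut-3-yn-1-yl]-1,2,3-trimethoxybenzene; 16 allyl(methoxy)ketene
Product: 17 (2S,3S,5S)-5-allyl-5-methoxy-3-methyl-2-(3,4,5-trimethoxyphenyl)-3,5-dihydro-1-benzofuran-6(2H)-one
Conditions: Ni(cod)2 (15 mol %), DIOP (16 mol %; ligand enantiomer chosen for (5S)-17), toluene, 0 °C; 10 and 16 (2 equiv) added separately by syringe pump over 5 h; then rt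
Reagents that add atoms: none
Why: Proposed new method: the diphosphine-bound zerovalent nickel should couple the two alkynes of 10 oxidatively to a bicyclic nickelacyclopentadiene (C3a–C7a, five-membered ring B closed by 1,6-diyne oxidative cyclisation), the C=C bond of ketene 16 should then insert into the Ni–C7 bond (C6–C7), and C4–C5 reductive elimination from the resulting seven-membered nickelacycle should close six-membered ring A, a net [2+2+2] cycloaddition. The closest known reaction type is the [2+2+2] cycloaddition of carbon-tethered internal diynes with isolable disubstituted ketenes under zerovalent nickel and a 1,4-diphosphine, which gives 6,6-disubstituted cyclohexa-2,4-dienones; an ynol ether terminus, terminal alkynes and a transient alkoxyketene go beyond it. The step needs one orientation of the ketene (carbonyl carbon C6 to C7, C5 to C4), and the ynol ether oxygen secures it by making C7 and the Ni–C7 bond the nucleophilic site that the electrophilic ketene carbon seeks. The new stereocentre C5 is set when nickel selects a face of the ketene, so it is controlled by the chiral diphosphine DIOP (a chiral analogue of the ligand of the known reaction), because the C3 methyl group is too remote to direct it; the C5 epimer is removed by chromatography. Separate slow addition of both partners at 0 °C keeps free ynol ether and free ketene scarce and should suppress their direct [2+2] cycloaddition, ketene dimerisation and alkyne oligomerisation, while the salt-free ketene solution spares the catalyst from acid chloride and ammonium chloride. With C5 quaternary, ring A has no route to a phenol, and the product is isolated below 30 °C to avoid sigmatropic shifts of the allyl group.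

Compound list
1 | (R)-but-3-yn-2-ol | C#C[C@@H](C)O | starting material
2 | (R)-but-3-yn-2-yl methanesulfonate | C#C[C@@H](C)OS(C)(=O)=O | intermediate
3 | 3,4,5-trimethoxybenzaldehyde | COc1cc(C=O)cc(OC)c1OC | starting material
4 | (aS)-buta-1,2-dien-1-yl(ethyl)zinc | CC[Zn]C([H])=[C@@]=C([H])C | intermediate
5 | (1S,2S)-2-methyl-1-(3,4,5-trimethoxyphenyl)but-3-yn-1-ol | O[C@H](c1cc(OC)c(OC)c(OC)c1)[C@@H](C)C#C | intermediate
6 | trichloroethylene | ClC=C(Cl)Cl | starting material
7 | potassium (1S,2S)-2-methyl-1-(3,4,5-trimethoxyphenyl)but-3-yn-1-olate | [K+].[O-][C@H](c1cc(OC)c(OC)c(OC)c1)[C@@H](C)C#C | intermediate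
8 | 5-[(1S,2S)-1-{[(E)-1,2-dichloroethenyl]oxy}-2-methylbut-3-yn-1-yl]-1,2,3-trimethoxybenzene | Cl/C=C(/Cl)O[C@H](c1cc(OC)c(OC)c(OC)c1)[C@@H](C)C#C | intermediate
9 | dilithium derivative of 10 (lithium alkynyl ether and lithium acetylide) | [Li]C#CO[C@H](c1cc(OC)c(OC)c(OC)c1)[C@@H](C)C#C[Li] | intermediate
10 | 5-[(1S,2S)-1-(ethynyloxy)-2-methylbut-3-yn-1-yl]-1,2,3-trimethoxybenzene | C#CO[C@H](c1cc(OC)c(OC)c(OC)c1)[C@@H](C)C#C | intermediate
11 | methoxyacetic acid | COCC(=O)O | starting material
12 | allyl bromide | C=CCBr | starting material
13 | dilithium 2-methoxyethene-1,1-diolate | [Li+].[Li+].[O-]C([O-])=COC | intermediate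
14 | racemic 2-methoxypent-4-enoic acid | C=CCC(OC)C(=O)O | intermediate
15 | racemic 2-methoxypent-4-enoyl chloride | C=CCC(OC)C(=O)Cl | intermediate
16 | allyl(methoxy)ketene (2-methoxypenta-1,4-dien-1-one) | C=CCC(OC)=C=O | intermediate
17 | (2S,3S,5S)-5-allyl-5-methoxy-3-methyl-2-(3,4,5-trimethoxyphenyl)-3,5-dihydro-1-benzofuran-6(2H)-one | C=CC[C@]1(OC)C=C2C(=CC1=O)O[C@H](c1cc(OC)c(OC)c(OC)c1)[C@H]2C | target

Total step count: 7 (steps 1 to 3 lead to the diyne, steps 4 to 6 to the ketene, step 7 joins them).
Longest linear sequence: 4 steps (steps 1, 2, 3 and 7; the ketene branch, steps 4, 5, 6 and 7, is equally long).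

Steps most likely to fail

Step 7 (Proposed new method). The direct [2+2] cycloaddition of the ketene with the ynol ether may outrun the nickel cycle. The ketene may also dimerise or lose CO at nickel, the terminal alkynes may oligomerise, the ketene may insert with the opposite orientation, and the facial selectivity at C5 may be poor. The fallback uses known chemistry, a cation–alkene route in place of the cycloaddition; it sets out from aldehyde 3 and comes back at target 17. Julia–Kocienski olefination of 3 with 5-(ethylsulfonyl)-1-phenyl-1H-tetrazole and KN(SiMe3)2 should give (E)-1,2,3-trimethoxy-5-(prop-1-en-1-yl)benzene F1. In parallel, commercial 3,4-dimethoxyphenol is O-allylated with 12 and K2CO3 to 4-(allyloxy)-1,2-dimethoxybenzene F2. Claisen rearrangement of F2 at about 190 °C should give 2-allyl-4,5-dimethoxyphenol F3, and oxidation with PhI(OAc)2 in MeOH then gives the quinone monoketal 2-allyl-4,4,5-trimethoxycyclohexa-2,5-dien-1-one F4. A strong acid (TfOH, MeCN, −30 °C) ionises F4 to an alkoxy-stabilised cation, which adds to F1 at its allyl-bearing carbon; the carbonyl oxygen then traps the benzylic cation. After chromatographic removal of isomers this should leave the racemic angular adduct (2S*,3S*,3aR*)-3a-allyl-5-methoxy-3-methyl-2-(3,4,5-trimethoxyphenyl)-3,3a-dihydro-1-benzofuran-6(2H)-one F5. Brief heating of F5 in toluene should move the allyl group suprafacially from C3a to C5 by a [3,3] shift, a rearrangement known for this family of neolignans, and give racemic 17. Preparative HPLC on a chiral stationary phase then separates 17 from its enantiomer (2R,3R,5R)-5-allyl-5-methoxy-3-methyl-2-(3,4,5-trimethoxyphenyl)-3,5-dihydro-1-benzofuran-6(2H)-one F6.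

Step 3. O-Vinylation of the hindered benzylic alkoxide may stay incomplete, the free alkyne may suffer base-induced cyclisation, isomerisation or acetylide attack on dichloroacetylene, and the acid- and heat-sensitive benzylic ynol ether may be lost during isolation. The fallback avoids the alkoxide and dichloroacetylene; it sets out from alcohol 5 and comes back at diyne 10. Formylation of 5 with acetic formic anhydride and pyridine gives (1S,2S)-2-methyl-1-(3,4,5-trimethoxyphenyl)but-3-yn-1-yl formate F7. Dichloromethylenation of the formate carbonyl with PPh3 and CCl4 (THF, 60 °C) gives 5-[(1S,2S)-1-[(2,2-dichloroethenyl)oxy]-2-methylbut-3-yn-1-yl]-1,2,3-trimethoxybenzene F8. Treatment of F8 with n-BuLi (3.3 equiv, THF, −78 °C) and a MeOH quench should then give 10 by elimination and chlorine–lithium exchange.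

Step 2. The allenylzinc may partly racemise before it adds to the electron-rich, slowly reacting aromatic aldehyde, and the anti selectivity may be incomplete. The fallback replaces chirality transfer from the mesylate by catalyst control with a configurationally stable boron reagent; it sets out from aldehyde 3 and comes back at alcohol 5. Commercial racemic but-3-yn-2-ol is converted with ClCO2Me and pyridine into racemic but-3-yn-2-yl methyl carbonate F9. SN2' borylation of F9 with B2pin2 (CuCl, KOt-Bu, Xantphos) gives racemic 2-(buta-1,2-dien-1-yl)-4,4,5,5-tetramethyl-1,3,2-dioxaborolane F10. Aldehyde 3 is then treated with an excess of F10 and the chiral phosphoric acid TRIP (the antipode that delivers the 1S carbinol) in toluene at −30 °C. The acid selects one enantiomer of the reagent and one aldehyde face in a closed chair transition state, which should give the anti alcohol 5 directly.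

Further compounds
F1 | step 7 | (E)-1,2,3-trimethoxy-5-(prop-1-en-1-yl)benzene | C/C=C/c1cc(OC)c(OC)c(OC)c1
F2 | step 7 | 4-(allyloxy)-1,2-dimethoxybenzene | C=CCOc1ccc(OC)c(OC)c1
F3 | step 7 | 2-allyl-4,5-dimethoxyphenol | C=CCc1cc(OC)c(OC)cc1O
F4 | step 7 | 2-allyl-4,4,5-trimethoxycyclohexa-2,5-dien-1-one | C=CCC1=CC(OC)(OC)C(OC)=CC1=O
F5 | step 7 | racemic (2S*,3S*,3aR*)-3a-allyl-5-methoxy-3-methyl-2-(3,4,5-trimethoxyphenyl)-3,3a-dihydro-1-benzofuran-6(2H)-one (2S,3S,3aR enantiomer written) | C=CC[C@@]12C=C(OC)C(=O)C=C1O[C@H](c1cc(OC)c(OC)c(OC)c1)[C@H]2C
F6 | step 7 | (2R,3R,5R)-5-allyl-5-methoxy-3-methyl-2-(3,4,5-trimethoxyphenyl)-3,5-dihydro-1-benzofuran-6(2H)-one | C=CC[C@@]1(OC)C=C2C(=CC1=O)O[C@@H](c1cc(OC)c(OC)c(OC)c1)[C@@H]2C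
F7 | step 3 | (1S,2S)-2-methyl-1-(3,4,5-trimethoxyphenyl)but-3-yn-1-yl formate | O=CO[C@H](c1cc(OC)c(OC)c(OC)c1)[C@@H](C)C#C
F8 | step 3 | 5-[(1S,2S)-1-[(2,2-dichloroethenyl)oxy]-2-methylbut-3-yn-1-yl]-1,2,3-trimethoxybenzene | ClC(Cl)=CO[C@H](c1cc(OC)c(OC)c(OC)c1)[C@@H](C)C#C
F9 | step 2 | racemic but-3-yn-2-yl methyl carbonate | C#CC(C)OC(=O)OC
F10 | step 2 | racemic 2-(buta-1,2-dien-1-yl)-4,4,5,5-tetramethyl-1,3,2-dioxaborolane | CC=C=CB1OC(C)(C)C(C)(C)O1
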